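**Retrosynthetic overview**
1. Target 13 comes from silyl ether 12 by desilylation.
2. Key disconnection: the C2–C1' bond between ring C and ring B. Aryl bromide 7 and racemic acid 11 are joined by a decarboxylative nickel/photoredox radical cross-coupling that sets (2S).
3. 7 comes from (R)-epoxide 6 (radical Cp2TiCl isomerisation), 6 from Shi mono-epoxidation of 5, and 5 from double ortho-prenylation of 4-bromophenol 1.
4. 11 comes from resorcinol 8 and maleic anhydride 9 (Friedel–Crafts acylation, then oxa-Michael closure).
5. Ring order: rings A and B are bought as arenes; ring C is closed in step 5 and joined to ring B in step 6.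

Assumption: the sense of induction in step 6 is set by the choice of ligand enantiomer; the enantiomer that gives (2S) on a model aryl bromide is the one used.

**Step 1**
Reactants: 1 4-bromophenol; 2 1-bromo-3-methylbut-2-ene (prenyl bromide, 2.2 equiv)
Product: 4 4-bromo-2,6-bis(3-methylbut-2-en-1-yl)phenol, via 4-bromo-2-prenylphenol 3 (not isolated)
Conditions: NaH (2.2 equiv), toluene, 0 °C to rt, 2 added in two portions, 16 h
Reagents that add atoms: none
Why: Phenoxide ortho C-alkylation: the sodium phenoxide, a tight ion pair in toluene, is alkylated at the ortho carbon, the para position is blocked by bromine, and the second equivalent of base and bromide repeats this at the other ortho position; the O-prenyl ether and residual 3 are removed by chromatography (about 35–45% expected).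

**Step 2**
Reactants: 4 4-bromo-2,6-bis(3-methylbut-2-en-1-yl)phenol
Product: 5 tert-butyl[4-bromo-2,6-bis(3-methylbut-2-en-1-yl)phenoxy]dimethylsilane
Conditions: TBSCl (1.5 equiv), imidazole (3 equiv), DMF, 40 °C
Reagents that add atoms: tert-butyldimethylsilyl chloride, CC(C)(C)[Si](C)(C)Cl
Why: Standard silyl ether formation; masking the phenol stops it from opening the epoxide of step 3 and from acting as a hydrogen-atom donor in the radical steps 4 and 6.

**Step 3**
Reactants: 5 tert-butyl[4-bromo-2,6-bis(3-methylbut-2-en-1-yl)phenoxy]dimethylsilane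
Product: 6 tert-butyl[4-bromo-2-{[(2R)-3,3-dimethyloxiran-2-yl]methyl}-6-(3-methylbut-2-en-1-yl)phenoxy]dimethylsilane
Conditions: D-fructose-derived Shi ketone (0.3 equiv), KHSO5 (0.7 equiv, as 2KHSO5·KHSO4·K2SO4), K2CO3, Bu4NHSO4 (cat.), MeCN–CH2(OMe)2/aq. Na2B4O7 buffer (pH 10.5), 0 °C, stopped near 55% conversion; 5 recovered and recycled
Reagents that add atoms: potassium peroxymonosulfate KHSO5, [K+].[O-]S(=O)(=O)OO
Why: Shi asymmetric epoxidation: the chiral dioxirane attacks the trisubstituted alkene through the spiro transition state and gives the (R)-epoxide (typically above 90% ee); the two prenyl groups are homotopic, so the reaction is stopped early and the mono-epoxide is separated from recovered 5 and a little bis-epoxide (ceiling about 45% per pass).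

**Step 4**
Reactants: 6 tert-butyl[4-bromo-2-{[(2R)-3,3-dimethyloxiran-2-yl]methyl}-6-(3-methylbut-2-en-1-yl)phenoxy]dimethylsilane
Product: 7 (2R)-1-[5-bromo-2-(tert-butyldimethylsilyloxy)-3-(3-methylbut-2-en-1-yl)phenyl]-3-methylbut-3-en-2-ol
Conditions: Cp2TiCl2 (2.5 equiv), Mn dust (8 equiv), dry degassed THF, rt (forms Cp2TiCl, trivalent titanium); add 6, rt, 2 h; cold 1 M HCl work-up
Reagents that add atoms: none
Why: Radical epoxide isomerisation (Nugent–RajanBabu opening): Cp2TiCl cleaves the C–O bond at the tertiary carbon to give a β-titanoxy tertiary radical, a second Cp2TiCl removes a methyl hydrogen (mixed disproportionation) to leave the isopropenyl group, and because the C–O bond at the stereocentre is never broken the (R) configuration is kept.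

**Step 5**
Reactants: 8 resorcinol; 9 maleic anhydride
Product: 11 racemic 7-hydroxy-4-oxochroman-2-carboxylic acid, via aroylacrylic acid 10 (not isolated)
Conditions: AlCl3 (3 equiv), PhNO2–ClCH2CH2Cl, 0 to 60 °C; ice/2 M HCl; crude solid in aq. NaHCO3, rt, 12 h; HCl to pH 1, filter
Reagents that add atoms: none
Why: Friedel–Crafts acylation of resorcinol at C4 gives the aroylacrylic acid, and the ortho phenol then adds to the enone β-carbon (intramolecular oxa-Michael, 6-endo) to close ring C; the product is racemic, which does not matter because this centre becomes a planar radical in step 6.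

**Step 6**
Reactants: 7 (2R)-1-[5-bromo-2-(tert-butyldimethylsilyloxy)-3-(3-methylbut-2-en-1-yl)phenyl]-3-methylbut-3-en-2-ol; 11 racemic 7-hydroxy-4-oxochroman-2-carboxylic acid (1.5 equiv)
Product: 12 (2S)-2-[4-(tert-butyldimethylsilyloxy)-3-[(2R)-2-hydroxy-3-methylbut-3-en-1-yl]-5-(3-methylbut-2-en-1-yl)phenyl]-7-hydroxy-2,3-dihydro-4H-chromen-4-one
Conditions: NiCl2(dme) (10 mol %), chiral cyano-bis(oxazoline) 2,2-bis[(4S)-4-(4-tert-butylphenyl)-4,5-dihydro-1,3-oxazol-2-yl]acetonitrile (12 mol %), Ir[dF(CF3)ppy]2(dtbbpy)PF6 (2 mol %), K2HPO4 (1.5 equiv), degassed DMF, 450 nm LEDs, 25 °C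
Reagents that add atoms: none
Why: Proposed new method: the excited iridium photocatalyst oxidises the carboxylate of 11, loss of CO2 gives the planar α-oxy C2 radical (both enantiomers of 11 converge), the chiral nickel catalyst adds oxidatively to the C–Br bond of 7, captures the radical and forms the C2–aryl bond by reductive elimination from a trivalent nickel aryl alkyl complex in which the ligand distinguishes the ring-oxygen side from the CH2C=O side, giving (2S); the closest known reactions are the nickel/photoredox decarboxylative arylation of α-oxy acids with an achiral bipyridine (racemic) and its enantioconvergent variant for N-protected α-amino acids with this ligand class; the weak base leaves the 7-OH largely protonated, the alkenes do not trap the nucleophilic radical and the (R) carbinol is untouched.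

**Step 7**
Reactants: 12 (2S)-2-[4-(tert-butyldimethylsilyloxy)-3-[(2R)-2-hydroxy-3-methylbut-3-en-1-yl]-5-(3-methylbut-2-en-1-yl)phenyl]-7-hydroxy-2,3-dihydro-4H-chromen-4-one
Product: 13 (2S)-7-hydroxy-2-[4-hydroxy-3-[(2R)-2-hydroxy-3-methylbut-3-en-1-yl]-5-(3-methylbut-2-en-1-yl)phenyl]-2,3-dihydro-4H-chromen-4-one
Conditions: tetrabutylammonium fluoride (1.2 equiv), AcOH (1.5 equiv), THF, 0 °C to rt
Reagents that add atoms: none
Why: Fluoride-mediated desilylation under acetic acid buffering; the near-neutral medium avoids the base-triggered retro-oxa-Michael ring opening that would racemise C2 and leaves the prenyl group and the allylic alcohol untouched.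

**Compound list**
1 | 4-bromophenol | Oc1ccc(Br)cc1 | starting material
2 | 1-bromo-3-methylbut-2-ene (prenyl bromide) | CC(C)=CCBr | starting material
3 | 4-bromo-2-(3-methylbut-2-en-1-yl)phenol | CC(C)=CCc1cc(Br)ccc1O | intermediate
4 | 4-bromo-2,6-bis(3-methylbut-2-en-1-yl)phenol | CC(C)=CCc1cc(Br)cc(CC=C(C)C)c1O | intermediate
5 | tert-butyl[4-bromo-2,6-bis(3-methylbut-2-en-1-yl)phenoxy]dimethylsilane | CC(C)=CCc1cc(Br)cc(CC=C(C)C)c1O[Si](C)(C)C(C)(C)C | intermediate
6 | tert-butyl[4-bromo-2-{[(2R)-3,3-dimethyloxiran-2-yl]methyl}-6-(3-methylbut-2-en-1-yl)phenoxy]dimethylsilane | CC(C)=CCc1cc(Br)cc(C[C@H]2OC2(C)C)c1O[Si](C)(C)C(C)(C)C | intermediate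
7 | (2R)-1-[5-bromo-2-(tert-butyldimethylsilyloxy)-3-(3-methylbut-2-en-1-yl)phenyl]-3-methylbut-3-en-2-ol | C=C(C)[C@H](O)Cc1cc(Br)cc(CC=C(C)C)c1O[Si](C)(C)C(C)(C)C | intermediate
8 | resorcinol (benzene-1,3-diol) | Oc1cccc(O)c1 | starting material
9 | maleic anhydride | O=C1OC(=O)C=C1 | starting material
10 | (E)-4-(2,4-dihydroxyphenyl)-4-oxobut-2-enoic acid | O=C(O)/C=C/C(=O)c1ccc(O)cc1O | intermediate
11 | racemic 7-hydroxy-4-oxochroman-2-carboxylic acid | O=C(O)C1CC(=O)c2ccc(O)cc2O1 | intermediate
12 | (2S)-2-[4-(tert-butyldimethylsilyloxy)-3-[(2R)-2-hydroxy-3-methylbut-3-en-1-yl]-5-(3-methylbut-2-en-1-yl)phenyl]-7-hydroxy-2,3-dihydro-4H-chromen-4-one | C=C(C)[C@H](O)Cc1cc([C@@H]2CC(=O)c3ccc(O)cc3O2)cc(CC=C(C)C)c1O[Si](C)(C)C(C)(C)C | intermediate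
13 | (2S)-7-hydroxy-2-[4-hydroxy-3-[(2R)-2-hydroxy-3-methylbut-3-en-1-yl]-5-(3-methylbut-2-en-1-yl)phenyl]-2,3-dihydro-4H-chromen-4-one | C=C(C)[C@H](O)Cc1cc([C@@H]2CC(=O)c3ccc(O)cc3O2)cc(CC=C(C)C)c1O | target

**Totals**
Total step count: 7. Longest linear sequence: 6 (steps 1, 2, 3, 4, 6, 7); step 5 is a one-step branch.

**Three steps most likely to fail**

Step 6. The enantioconvergent radical coupling is new for an α-oxy acid. The risks are low ee, slow oxidative addition to the electron-rich bromide, and interference by the free phenol of 11. The fallback sets out from 7 and 11 and comes back at 12. Bromine–lithium exchange on 7 (n-BuLi, 2.1 equiv, THF, −78 °C, the first equivalent being consumed by the alcohol), then B(OiPr)3 and dilute acid, gives [4-(tert-butyldimethylsilyloxy)-3-[(2R)-2-hydroxy-3-methylbut-3-en-1-yl]-5-(3-methylbut-2-en-1-yl)phenyl]boronic acid F1. Acid 11 is converted by photochemical decarboxylative desaturation (9-mesitylacridine, Co(dmgH)2(py)Cl, 400 nm LEDs, CH2Cl2) into 7-hydroxy-4H-chromen-4-one F2. An asymmetric conjugate arylation then adds F1 to F2 to give 12: Pd(OCOCF3)2 (5 mol %), the enantiomer of t-BuPyOX that gives the (2S) series, NH4PF6, H2O, ClCH2CH2Cl, 60 °C. Step 7 follows unchanged.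

Step 1. Double ortho C-prenylation competes with O-alkylation and stops partly at 3, so the yield may be poor. The fallback sets out from 1 and comes back at 4. O-Allylation (allyl bromide, K2CO3, acetone, reflux) gives 1-(allyloxy)-4-bromobenzene F3. Claisen rearrangement (N,N-diethylaniline, 200 °C) gives 2-allyl-4-bromophenol F4. A second O-allylation gives 2-allyl-1-(allyloxy)-4-bromobenzene F5, and a second Claisen rearrangement gives 2,6-diallyl-4-bromophenol F6. Cross-metathesis of F6 with excess 2-methylbut-2-ene (second-generation Grubbs catalyst RuCl2(=CHPh)(H2IMes)(PCy3), CH2Cl2, 40 °C) turns both allyl groups into prenyl groups and gives 4.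

Step 5. Unprotected resorcinol may be acylated twice or give condensation dyes with the anhydride under AlCl3. The fallback sets out from 8 and comes back at 10, which closes to 11 under the NaHCO3 treatment of step 5. Nencki acylation of 8 with acetic acid and ZnCl2 (140 °C) gives 1-(2,4-dihydroxyphenyl)ethan-1-one F7. Acid-catalysed aldol condensation of F7 with glyoxylic acid monohydrate (AcOH, cat. HCl, reflux) gives 10.

**Further compounds**
F1 | step 6 | [4-(tert-butyldimethylsilyloxy)-3-[(2R)-2-hydroxy-3-methylbut-3-en-1-yl]-5-(3-methylbut-2-en-1-yl)phenyl]boronic acid | C=C(C)[C@H](O)Cc1cc(B(O)O)cc(CC=C(C)C)c1O[Si](C)(C)C(C)(C)C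
F2 | step 6 | 7-hydroxy-4H-chromen-4-one | O=c1ccoc2cc(O)ccc12
F3 | step 1 | 1-(allyloxy)-4-bromobenzene | C=CCOc1ccc(Br)cc1
F4 | step 1 | 2-allyl-4-bromophenol | C=CCc1cc(Br)ccc1O
F5 | step 1 | 2-allyl-1-(allyloxy)-4-bromobenzene | C=CCOc1ccc(Br)cc1CC=C
F6 | step 1 | 2,6-diallyl-4-bromophenol | C=CCc1cc(Br)cc(CC=C)c1O
F7 | step 5 | 1-(2,4-dihydroxyphenyl)ethan-1-one | CC(=O)c1ccc(O)cc1O
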